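The oxolane ring is closed at C4–C5. The feature exploited is that C5 is an unsubstituted methylene between ring oxygen O1 and C4, while C4 bears an exocyclic carbon. C5 can therefore be released as an α-alkoxymethyl radical by photoredox decarboxylation of an O1-carboxymethyl ether and add 5-exo to a vinyl group on C3. Co(dmgH)2(py)Cl then desaturates the adduct, so both C4 epimers converge on one 4-methylideneoxolane. The precursor is acyclic: an anti-2-vinyl-1,3-diol monoether whose C2 and C3 come from one iridium-catalysed (hydroxymethyl)allylation of veratraldehyde. Face-selective hydroboration then sets C4 cis to C3, and B-alkyl Suzuki coupling adds the guaiacyl ring.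

Key step: step 4

Numbering used throughout: oxolane O1, C2 (3,4-dimethoxyphenyl), C3 (CH2OH), C4 (arylmethyl), C5 (CH2).

Assumption: the ligand antipode written in step 1 is taken to deliver the (1S,2R) diol; should it deliver the mirror image, the other antipode is used.

Step 1
Reactants: 1 3,4-dimethoxybenzaldehyde; 2 4-ethenyl-1,3-dioxolan-2-one (racemic)
Product: 3 (1S,2R)-1-(3,4-dimethoxyphenyl)-2-ethenylpropane-1,3-diol
Conditions: [Ir(cod)Cl]2 (2.5 mol%), (S)-SEGPHOS (5 mol%), 4-cyano-3-nitrobenzoic acid (10 mol%), K3PO4 (5 mol%), iPrOH (2 equiv), THF, 60 °C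
Reagents that add atoms: none
Why: Iridium-catalysed transfer-hydrogenative carbonyl (hydroxymethyl)allylation, in which decarboxylative ionisation of 2 gives a hydroxymethyl-substituted π-allyl iridium species whose (E)-σ-allyl form should add to 1 through a closed chair transition state (C1–OH anti to C2–CH2OH), the chiral bisphosphine choosing the aldehyde face so that both stereocenters (1S,2R) are set, with propan-2-ol as terminal reductant.

Step 2
Reactants: 3 (1S,2R)-1-(3,4-dimethoxyphenyl)-2-ethenylpropane-1,3-diol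
Product: 4 (1S,2R)-1-(3,4-dimethoxyphenyl)-2-({[tri(propan-2-yl)silyl]oxy}methyl)but-3-en-1-ol
Conditions: TIPSCl (1.05 equiv), imidazole, CH2Cl2, 0 °C
Reagents that add atoms: triisopropylsilyl chloride (TIPSCl), CC(C)[Si](Cl)(C(C)C)C(C)C
Why: Silyl ether formation that should be kinetically selective for the unhindered primary hydroxyl over the secondary benzylic one because of the bulk of the triisopropylsilyl group; no stereocenter is touched.

Step 3
Reactants: 4 (1S,2R)-1-(3,4-dimethoxyphenyl)-2-({[tri(propan-2-yl)silyl]oxy}methyl)but-3-en-1-ol; 5 bromoacetic acid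
Product: 6 2-{[(1S,2R)-1-(3,4-dimethoxyphenyl)-2-({[tri(propan-2-yl)silyl]oxy}methyl)but-3-en-1-yl]oxy}acetic acid
Conditions: NaH (3 equiv), THF, 0 °C; then 5, 0 °C to 45 °C; 1 M HCl work-up
Reagents that add atoms: none
Why: Williamson etherification of the sodium alkoxide of 4 with sodium bromoacetate formed in the flask should install the O1–CH2–CO2H radical precursor, the triisopropylsilyl ether being chosen because it resists O-to-O silyl migration under these basic conditions.

Step 4
Reactants: 6 2-{[(1S,2R)-1-(3,4-dimethoxyphenyl)-2-({[tri(propan-2-yl)silyl]oxy}methyl)but-3-en-1-yl]oxy}acetic acid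
Product: 7 {[(2S,3R)-2-(3,4-dimethoxyphenyl)-4-methylideneoxolan-3-yl]methoxy}tri(propan-2-yl)silane
Conditions: Ir[dF(CF3)ppy]2(dtbbpy)PF6 (1 mol%), Co(dmgH)2(py)Cl (5 mol%), Cs2CO3 (20 mol%), degassed DME (0.02 M), blue LEDs, rt
Reagents that add atoms: none
Why: Photoexcited Ir[dF(CF3)ppy]2(dtbbpy)PF6 should oxidise the caesium carboxylate of 6, loss of CO2 gives the nucleophilic α-alkoxymethyl radical at C5, this adds to the internal vinyl carbon (C4) to leave a primary radical on the exocyclic carbon, and divalent cobalt (from Co(dmgH)2(py)Cl) intercepts that radical and removes the C4 hydrogen, the trivalent cobalt hydride releasing H2 while the reduced photocatalyst returns cobalt to the divalent state. The closest known reaction type is the photoredox/Co(dmgH)2(py)Cl decarboxylative radical Heck-type (desaturative) coupling of carboxylic acids with alkenes, run here intramolecularly in the manner of a cobalt-mediated alkyl-Heck cyclisation. The oxolane ring closes in the 5-exo-trig mode (C5 radical onto C4=CH2). No stereocenter is created in the isolated product: C4 arises as a mixture of epimeric radicals that converge on one sp2 carbon, which makes the intrinsic trans preference of this cyclisation harmless, and C2 and C3 are not involved. The step needs cyclisation to outrun quenching of the C5 radical (served by high dilution and the fast 5-exo closure of 2-oxahex-5-enyl radicals), oxidation of the carboxylate in preference to the dimethoxyarene (the carboxylate has the lower oxidation potential), and a single alkene regiochemistry (C4 carries the only hydrogen β to the cobalt-bound carbon).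

Step 5
Reactants: 8 4-bromo-2-methoxyphenol
Product: 9 (4-bromo-2-methoxyphenoxy)tri(propan-2-yl)silane
Conditions: TIPSCl, imidazole, DMF, rt
Reagents that add atoms: triisopropylsilyl chloride (TIPSCl), CC(C)[Si](Cl)(C(C)C)C(C)C
Why: Routine phenol silylation, so that the aryl bromide is not deactivated as a para-phenoxide in the cross-coupling and both silyl groups can be removed in one final operation.

Step 6
Reactants: 7 {[(2S,3R)-2-(3,4-dimethoxyphenyl)-4-methylideneoxolan-3-yl]methoxy}tri(propan-2-yl)silane; 9 (4-bromo-2-methoxyphenoxy)tri(propan-2-yl)silane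
Product: 11 {[(2S,3R,4R)-2-(3,4-dimethoxyphenyl)-4-({3-methoxy-4-[tri(propan-2-yl)silyloxy]phenyl}methyl)oxolan-3-yl]methoxy}tri(propan-2-yl)silane, via the primary alkyl-9-BBN borane 10 (not isolated)
Conditions: 9-BBN (1.3 equiv), THF, 0 °C to rt; then 9, Pd(OAc)2 (5 mol%), SPhos (10 mol%), K3PO4 (3 equiv), THF/H2O, 60 °C
Reagents that add atoms: none
Why: Anti-Markovnikov syn-hydroboration by the bulky 9-BBN should occur on the alkene face opposite the adjacent C3 silyloxymethyl group, which places the new C4–H trans and the CH2B group cis to the C3 substituent (4R), and the primary alkylborane then undergoes B-alkyl Suzuki–Miyaura coupling with 9 without touching C4.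

Step 7
Reactants: 11 {[(2S,3R,4R)-2-(3,4-dimethoxyphenyl)-4-({3-methoxy-4-[tri(propan-2-yl)silyloxy]phenyl}methyl)oxolan-3-yl]methoxy}tri(propan-2-yl)silane
Product: 12 4-{[(3R,4R,5S)-5-(3,4-dimethoxyphenyl)-4-(hydroxymethyl)oxolan-3-yl]methyl}-2-methoxyphenol
Conditions: TBAF (3 equiv), THF, 0 °C to rt; AcOH quench
Reagents that add atoms: none
Why: Fluoride-mediated desilylation should cleave the aryl and the primary alkyl triisopropylsilyl ethers in one operation under conditions that leave the three stereocenters and the benzylic ring ether untouched.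

Compound list

1 | 3,4-dimethoxybenzaldehyde | COc1ccc(C=O)cc1OC | starting material
2 | 4-ethenyl-1,3-dioxolan-2-one (racemic) | C=CC1COC(=O)O1 | starting material
3 | (1S,2R)-1-(3,4-dimethoxyphenyl)-2-ethenylpropane-1,3-diol | C=C[C@H](CO)[C@H](O)c1ccc(OC)c(OC)c1 | intermediate
4 | (1S,2R)-1-(3,4-dimethoxyphenyl)-2-({[tri(propan-2-yl)silyl]oxy}methyl)but-3-en-1-ol | C=C[C@H](CO[Si](C(C)C)(C(C)C)C(C)C)[C@H](O)c1ccc(OC)c(OC)c1 | intermediate
5 | bromoacetic acid | OC(=O)CBr | starting material
6 | 2-{[(1S,2R)-1-(3,4-dimethoxyphenyl)-2-({[tri(propan-2-yl)silyl]oxy}methyl)but-3-en-1-yl]oxy}acetic acid | C=C[C@H](CO[Si](C(C)C)(C(C)C)C(C)C)[C@H](OCC(=O)O)c1ccc(OC)c(OC)c1 | intermediate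
7 | {[(2S,3R)-2-(3,4-dimethoxyphenyl)-4-methylideneoxolan-3-yl]methoxy}tri(propan-2-yl)silane | C=C1CO[C@H](c2ccc(OC)c(OC)c2)[C@H]1CO[Si](C(C)C)(C(C)C)C(C)C | intermediate
8 | 4-bromo-2-methoxyphenol | COc1cc(Br)ccc1O | starting material
9 | (4-bromo-2-methoxyphenoxy)tri(propan-2-yl)silane | COc1cc(Br)ccc1O[Si](C(C)C)(C(C)C)C(C)C | intermediate
10 | 9-{[(3R,4R,5S)-5-(3,4-dimethoxyphenyl)-4-({[tri(propan-2-yl)silyl]oxy}methyl)oxolan-3-yl]methyl}-9-borabicyclo[3.3.1]nonane | B1(C[C@H]2CO[C@H](c3ccc(OC)c(OC)c3)[C@H]2CO[Si](C(C)C)(C(C)C)C(C)C)C2CCCC1CCC2 | intermediate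
11 | {[(2S,3R,4R)-2-(3,4-dimethoxyphenyl)-4-({3-methoxy-4-[tri(propan-2-yl)silyloxy]phenyl}methyl)oxolan-3-yl]methoxy}tri(propan-2-yl)silane | COc1cc(C[C@H]2CO[C@H](c3ccc(OC)c(OC)c3)[C@H]2CO[Si](C(C)C)(C(C)C)C(C)C)ccc1O[Si](C(C)C)(C(C)C)C(C)C | intermediate
12 | 4-{[(3R,4R,5S)-5-(3,4-dimethoxyphenyl)-4-(hydroxymethyl)oxolan-3-yl]methyl}-2-methoxyphenol | COc1cc(C[C@H]2CO[C@H](c3ccc(OC)c(OC)c3)[C@H]2CO)ccc1O | target

Total step count: 7. Longest linear sequence: 6 steps (steps 1, 2, 3, 4, 6, 7); step 5 is a one-step side branch.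

Steps most likely to fail

Step 4. The C5 radical may be quenched by hydrogen-atom transfer before it cyclises, or the cobalt hydride may re-add and walk the exocyclic double bond into the ring. The fallback sets out from 6 and returns to 7 by a chain group-transfer cyclisation followed by a separate elimination. Esterification of 6 with 1-hydroxypyridine-2(1H)-thione (DCC, CH2Cl2, dark) should give the Barton ester F1. Visible-light photolysis at high dilution in benzene runs the same 5-exo closure in a radical chain and transfers the 2-pyridylthio group to the exocyclic carbon, giving the 2-pyridyl sulfide F2 as both C4 epimers, which is inconsequential. Oxidation with mCPBA at −78 °C should give the sulfoxide F3, whose thermal syn-elimination in toluene at 110 °C (the only β-hydrogen is on C4) comes back to the route at 7.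

Step 6. The borane may approach with poor facial selectivity (syn to the silyloxymethyl group), or transmetalation of the β-branched alkylborane may stall and lead to protodeboronation. The fallback sets out from 7 and returns to 11, setting C4 by hydrogenation instead of hydroboration. Mizoroki–Heck arylation of 7 with 9 (Pd(OAc)2, P(o-tol)3, Et3N, DMF, 100 °C) should give the 4-(arylmethylidene)oxolane F4 as an E/Z mixture. Hydrogenation over 10% Pd on carbon (H2, EtOAc, rt) should deliver hydrogen to the face of C4 anti to the C3 substituent from either alkene isomer, which comes back to the route at 11.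

Step 1. Anti-diastereoselectivity or enantioselectivity may erode with the electron-rich aldehyde, or the allyl donor may be consumed unproductively. The fallback sets out from 1 and returns to 3 by auxiliary control. But-3-enoic acid and (S)-4-benzyl-1,3-oxazolidin-2-one are joined through the pivaloyl mixed anhydride to give (4S)-4-benzyl-3-(but-3-enoyl)-1,3-oxazolidin-2-one F5. Its dibutylboron enolate (Bu2BOTf, iPr2NEt, CH2Cl2, −78 °C) should add to 1 at the α-carbon in an Evans syn-aldol reaction to give the aldol adduct F6. Reductive removal of the auxiliary with LiBH4 (THF, MeOH, 0 °C) comes back to the route at 3.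

Further compounds

F1 | step 4 | 2-sulfanylidenepyridin-1(2H)-yl 2-{[(1S,2R)-1-(3,4-dimethoxyphenyl)-2-({[tri(propan-2-yl)silyl]oxy}methyl)but-3-en-1-yl]oxy}acetate | C=C[C@H](CO[Si](C(C)C)(C(C)C)C(C)C)[C@H](OCC(=O)ON1C=CC=CC1=S)c1ccc(OC)c(OC)c1
F2 | step 4 | 2-({[(4R,5S)-5-(3,4-dimethoxyphenyl)-4-({[tri(propan-2-yl)silyl]oxy}methyl)oxolan-3-yl]methyl}sulfanyl)pyridine (both epimers at oxolane C3) | c1ccc(nc1)SCC1CO[C@H](c2ccc(OC)c(OC)c2)[C@H]1CO[Si](C(C)C)(C(C)C)C(C)C
F3 | step 4 | 2-({[(4R,5S)-5-(3,4-dimethoxyphenyl)-4-({[tri(propan-2-yl)silyl]oxy}methyl)oxolan-3-yl]methyl}sulfinyl)pyridine (isomer mixture) | O=S(CC1CO[C@H](c2ccc(OC)c(OC)c2)[C@H]1CO[Si](C(C)C)(C(C)C)C(C)C)c1ccccn1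
F4 | step 6 | {[(2S,3R)-2-(3,4-dimethoxyphenyl)-4-({3-methoxy-4-[tri(propan-2-yl)silyloxy]phenyl}methylidene)oxolan-3-yl]methoxy}tri(propan-2-yl)silane (E/Z mixture) | COc1cc(C=C2CO[C@H](c3ccc(OC)c(OC)c3)[C@H]2CO[Si](C(C)C)(C(C)C)C(C)C)ccc1O[Si](C(C)C)(C(C)C)C(C)C
F5 | step 1 | (4S)-4-benzyl-3-(but-3-enoyl)-1,3-oxazolidin-2-one | C=CCC(=O)N1[C@@H](Cc2ccccc2)COC1=O
F6 | step 1 | (4S)-4-benzyl-3-{(2S)-2-[(S)-(3,4-dimethoxyphenyl)(hydroxy)methyl]but-3-enoyl}-1,3-oxazolidin-2-one | C=C[C@H](C(=O)N1[C@@H](Cc2ccccc2)COC1=O)[C@H](O)c1ccc(OC)c(OC)c1
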